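The target is a 21-membered oxa-bridged metacyclophane: ring A (5-alkylresorcinol monoether) and ring B (2-alkyl-6-aryloxyhydroquinone) are joined by the ether oxygen and by a tetradecamethylene chain C1–C14 (C1 on ring B). Because this chain carries no functional group, the ring is closed in its middle, at C8–C9, far from both arenes, by ring-closing metathesis of a tri-O-benzyl diaryl ether bearing a non-8-enyl chain on ring B and a hept-6-enyl chain on ring A. The resulting C8=C9 alkene is saturated in the same hydrogenation that removes the three benzyl groups. The diene comes from two symmetrical dibromoarenes by mono-alkylation and an Ullmann ether coupling.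

Key step: step 6

Remark: compounds 1, 3, 9 and 10 are taken as catalogue compounds.
Remark: the macrocyclic alkene 14 is expected as an E/Z mixture; the E isomer is drawn, and both isomers should give the same product in step 7.

Step 1
Reactants: 1 2,6-dibromobenzene-1,4-diol
Product: 2 2,5-bis(benzyloxy)-1,3-dibromobenzene
Conditions: BnBr (2.4 equiv), K2CO3 (3 equiv), DMF, argon, rt → 50 °C
Reagents that add atoms: benzyl bromide, BrCc1ccccc1
Why: Williamson ether synthesis; both phenoxides, including the one flanked by two bromine atoms, should be benzylated by SN2 in DMF.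

Step 2
Reactants: 2 2,5-bis(benzyloxy)-1,3-dibromobenzene; 3 9-bromonon-1-ene
Product: 5 2,5-bis(benzyloxy)-1-bromo-3-(non-8-en-1-yl)benzene, via arylmagnesium chloride 4 (not isolated)
Conditions: i-PrMgCl·LiCl (1.05 equiv), THF, −15 → 0 °C; then 3 (1.3 equiv), Li2CuCl4 (5 mol %), NMP (4 equiv), 0 °C → rt
Reagents that add atoms: none
Why: Bromine–magnesium exchange (Knochel turbo-Grignard) is assisted by the ortho benzyloxy group and should stop after one bromine because the arylmagnesium ring resists a second exchange; the copper-catalysed Kochi-type sp2–sp3 coupling should take the primary bromide 3 in preference to the secondary by-product 2-bromopropane.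

Step 3
Reactants: 5 2,5-bis(benzyloxy)-1-bromo-3-(non-8-en-1-yl)benzene
Product: 8 2,5-bis(benzyloxy)-3-(non-8-en-1-yl)phenol, via aryllithium 6 (not isolated), via lithium aryltrimethoxyborate 7 (not isolated)
Conditions: n-BuLi (1.1 equiv), THF, −78 °C; B(OMe)3 (1.5 equiv), −78 °C → rt; 30% aq H2O2, 0 °C → rt
Reagents that add atoms: hydrogen peroxide, OO
Why: Bromine–lithium exchange, borate trapping and boronate oxidation (1,2-aryl shift from boron to oxygen) should turn C–Br into C–OH, while the remote terminal alkene and the benzyl ethers are inert at −78 °C and toward H2O2.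

Step 4
Reactants: 9 1-(benzyloxy)-3,5-dibromobenzene; 10 7-bromohept-1-ene
Product: 12 1-(benzyloxy)-3-bromo-5-(hept-6-en-1-yl)benzene, via arylmagnesium chloride 11 (not isolated)
Conditions: i-PrMgCl·LiCl (1.05 equiv), THF, 0 °C → rt; then 10 (1.3 equiv), Li2CuCl4 (5 mol %), NMP (4 equiv), 0 °C → rt
Reagents that add atoms: none
Why: Mono bromine–magnesium exchange is favoured by the inductive pull of the second bromine and the meta oxygen and is self-limiting; copper-catalysed Kochi-type coupling of the arylmagnesium with the primary bromide should install the hept-6-enyl chain.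

Step 5
Reactants: 8 2,5-bis(benzyloxy)-3-(non-8-en-1-yl)phenol; 12 1-(benzyloxy)-3-bromo-5-(hept-6-en-1-yl)benzene
Product: 13 1-(benzyloxy)-3-[2,5-bis(benzyloxy)-3-(non-8-en-1-yl)phenoxy]-5-(hept-6-en-1-yl)benzene
Conditions: CuI (10 mol %), N,N-dimethylglycine hydrochloride (30 mol %), Cs2CO3 (2 equiv), 1,4-dioxane, argon, 90 °C
Reagents that add atoms: none
Why: Ullmann diaryl ether coupling under Ma conditions; the aryl bromide has no ortho substituent and only meta donors, the phenoxide is electron-rich with a single ortho substituent, and copper does not touch the terminal alkenes.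

Step 6
Reactants: 13 1-(benzyloxy)-3-[2,5-bis(benzyloxy)-3-(non-8-en-1-yl)phenoxy]-5-(hept-6-en-1-yl)benzene
Product: 14 tri-O-benzyl (E)-8,9-didehydro macrocycle (21-membered ring; C8=C9 alkene in the chain)
Conditions: second-generation Grubbs catalyst RuCl2(=CHPh)(PCy3)(H2IMes) (5 mol %), 1,4-benzoquinone (10 mol %), CH2Cl2 (1 mM, slow addition of 13), 40 °C
Reagents that add atoms: none
Why: The ruthenium benzylidene exchanges with one terminal vinyl group to give a ruthenium alkylidene, which adds intramolecularly to the second vinyl group through a ruthenacyclobutane and cycloreverts to the C8=C9 alkene with loss of ethylene (Chauvin mechanism). The closest known reaction type is macrocyclic ring-closing metathesis of α,ω-dienes to large-ring cyclophanes and macrolides. The one ring that closes is the 21-membered ring, formed by end-to-end union of the two chain termini, a macrocyclisation without Baldwin constraint that is driven by escape of ethylene. No stereocentre is created, and the alkene geometry (E expected to predominate) is irrelevant because step 7 saturates it. The step needs ring closure to win over oligomerisation and over alkene migration: millimolar dilution favours the intramolecular path, both alkenes are unhindered monosubstituted olefins five and seven methylenes away from the arenes, the meta,meta diaryl ether hinge lets the two chains converge, and 1,4-benzoquinone intercepts ruthenium hydrides. Benzyl ethers and the diaryl ether should not bind or deactivate the catalyst.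

Step 7
Reactants: 14 tri-O-benzyl (E)-8,9-didehydro macrocycle
Product: 16 CNP0393720.0 (macrocyclic triol), via saturated tribenzyl ether 15 (not isolated)
Conditions: H2 (1 atm), 10% Pd/C, EtOAc/MeOH, rt; filtration under argon
Reagents that add atoms: none
Why: Heterogeneous catalytic hydrogenation should saturate the C8=C9 alkene first and then hydrogenolyse the three aryl benzyl ethers, leaving the diaryl ether and the arenes intact.

Compound list
1 | 2,6-dibromobenzene-1,4-diol | Oc1cc(Br)c(O)c(Br)c1 | starting material
2 | 2,5-bis(benzyloxy)-1,3-dibromobenzene | Brc1cc(OCc2ccccc2)cc(Br)c1OCc1ccccc1 | intermediate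
3 | 9-bromonon-1-ene | C=CCCCCCCCBr | starting material
4 | [2,5-bis(benzyloxy)-3-bromophenyl]magnesium chloride (LiCl complex) | Cl[Mg]c1cc(OCc2ccccc2)cc(Br)c1OCc1ccccc1 | intermediate
5 | 2,5-bis(benzyloxy)-1-bromo-3-(non-8-en-1-yl)benzene | C=CCCCCCCCc1cc(OCc2ccccc2)cc(Br)c1OCc1ccccc1 | intermediate
6 | [2,5-bis(benzyloxy)-3-(non-8-en-1-yl)phenyl]lithium | [Li]c1cc(OCc2ccccc2)cc(CCCCCCCC=C)c1OCc1ccccc1 | intermediate
7 | lithium [2,5-bis(benzyloxy)-3-(non-8-en-1-yl)phenyl]trimethoxyborate | [Li+].CO[B-](OC)(OC)c1cc(OCc2ccccc2)cc(CCCCCCCC=C)c1OCc1ccccc1 | intermediate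
8 | 2,5-bis(benzyloxy)-3-(non-8-en-1-yl)phenol | Oc1cc(OCc2ccccc2)cc(CCCCCCCC=C)c1OCc1ccccc1 | intermediate
9 | 1-(benzyloxy)-3,5-dibromobenzene | Brc1cc(Br)cc(OCc2ccccc2)c1 | starting material
10 | 7-bromohept-1-ene | C=CCCCCCBr | starting material
11 | [3-(benzyloxy)-5-bromophenyl]magnesium chloride (LiCl complex) | Cl[Mg]c1cc(Br)cc(OCc2ccccc2)c1 | intermediate
12 | 1-(benzyloxy)-3-bromo-5-(hept-6-en-1-yl)benzene | C=CCCCCCc1cc(Br)cc(OCc2ccccc2)c1 | intermediate
13 | 1-(benzyloxy)-3-[2,5-bis(benzyloxy)-3-(non-8-en-1-yl)phenoxy]-5-(hept-6-en-1-yl)benzene | C=CCCCCCc1cc(Oc2cc(OCc3ccccc3)cc(CCCCCCCC=C)c2OCc2ccccc2)cc(OCc2ccccc2)c1 | intermediate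
14 | tri-O-benzyl (E)-8,9-didehydro macrocycle: ring A (5-benzyloxy-1,3-phenylene) and ring B (2,5-bis(benzyloxy)-1,3-phenylene) joined by the ether oxygen and by an (E)-tetradec-8-ene-1,14-diyl chain, C1 on ring B next to its 2-benzyloxy carbon, C14 on ring A | c1c(OCc2ccccc2)cc3cc1Oc1cc(OCc2ccccc2)cc(c1OCc1ccccc1)CCCCCCC/C=C/CCCCC3 | intermediate
15 | saturated tribenzyl ether: as 14 with a tetradecane-1,14-diyl chain | c1c(OCc2ccccc2)cc3cc1Oc1cc(OCc2ccccc2)cc(c1OCc1ccccc1)CCCCCCCCCCCCCC3 | intermediate
16 | CNP0393720.0: ring A (5-hydroxy-1,3-phenylene) and ring B (2,5-dihydroxy-1,3-phenylene) joined by the ether oxygen and by a tetradecane-1,14-diyl chain, the chain on ring B ortho to the hydroxyl that is also ortho to the aryloxy group | Oc1cc2cc(c1)Oc1cc(O)cc(c1O)CCCCCCCCCCCCCC2 | target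

Total step count: 7
Longest linear sequence: 6 (steps 1, 2, 3, 5, 6, 7)

Steps most likely to fail

Step 6. Intermolecular metathesis may outrun ring closure and give oligomers, and double-bond migration before closure may give ring-contracted homologues. The fallback sets out from 13. Oxidative cleavage of both vinyl groups (OsO4 cat., NaIO4, 2,6-lutidine, dioxane/H2O, rt) should give 6-[3-(benzyloxy)-5-[2,5-bis(benzyloxy)-3-(8-oxooctyl)phenoxy]phenyl]hexanal F1. Its two aldehyde carbons are C8 and C9. An intramolecular McMurry coupling (TiCl3(DME)1.5, Zn–Cu couple, DME, reflux, slow addition of F1) should then form the same C8=C9 bond and return to the route at 14.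

Step 5. Ligand exchange and C–O bond formation at copper may be slow, so that protodebromination of 12 and oxidation of the electron-rich phenol 8 compete. The fallback sets out from 12 and 8. Bromine–lithium exchange of 12 and borylation (n-BuLi, THF, −78 °C; B(OMe)3; aq HCl) should give [3-(benzyloxy)-5-(hept-6-en-1-yl)phenyl]boronic acid F2. A Chan–Lam–Evans coupling of F2 with 8 at room temperature (Cu(OAc)2 20 mol %, pyridine, 4 Å molecular sieves, CH2Cl2, O2 balloon) should return to the route at 13.

Step 2 (step 4 is of the same type). The halogen–magnesium exchange may be incomplete or occur twice, and a sluggish sp2–sp3 coupling would leave the arylmagnesium to be protonated on work-up. The fallback sets out from 2. Monohydroboration of commercial nona-1,8-diene (4 equiv) with 9-BBN-H in THF should give 9-(non-8-en-1-yl)-9-borabicyclo[3.3.1]nonane F3. A B-alkyl Suzuki–Miyaura coupling of F3 with 2 (2 equiv, to favour mono-coupling; the excess is recovered) under Pd(dppf)Cl2, K3PO4, THF/DMF/H2O, 50 °C should return to the route at 5.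

Further compounds
F1 | step 6 | 6-[3-(benzyloxy)-5-[2,5-bis(benzyloxy)-3-(8-oxooctyl)phenoxy]phenyl]hexanal | O=CCCCCCc1cc(Oc2cc(OCc3ccccc3)cc(CCCCCCCC=O)c2OCc2ccccc2)cc(OCc2ccccc2)c1
F2 | step 5 | [3-(benzyloxy)-5-(hept-6-en-1-yl)phenyl]boronic acid | C=CCCCCCc1cc(B(O)O)cc(OCc2ccccc2)c1
F3 | step 2 | 9-(non-8-en-1-yl)-9-borabicyclo[3.3.1]nonane | C=CCCCCCCCB1C2CCCC1CCC2
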